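**Retrosynthetic overview**

1. The strategy rests on the C8–C16 bond, the one bond common to the cyclopentanone ring B (C5–C6–C7–C8–C16) and the nine-membered aza-ring C (C8 to C16 through N12). Without it, both rings merge into one twelve-membered ring fused to ring A at C5–C16, with C16 α to a C1 ketone.
2. Target ⇒ tricyclic ketone 25 (C1 ketone, C3–H methyl, C7 dioxolane, N-Boc) by ring-A adjustment: Saegusa oxidation, Luche reduction, hydroxyl-directed epoxidation, hydride opening, acetylation, deprotection.
3. 25 ⇒ macrocyclic (Z)-bromoalkene ketone 23 by transannular palladium coupling of the C1 enolate (through C16) with the C8 vinyl bromide; this makes rings B and C and the quaternary C16 in one event.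
4. 23 ⇒ open-chain aldehyde β-ketophosphonate 17 (Horner–Wadsworth–Emmons closure at C8=C9, then bromination and C7 ketalisation) ⇒ enone 11 + allylsilane 12 (Sakurai, C5–C6) ⇒ iodoenone 6 + carbamate 9 (B-alkyl Suzuki, C15–C16) ⇒ (R)-pulegone.
5. Ring order: ring A (from pulegone) → twelve-membered ring → rings B and C together.

Key step: step 17

Remark: skeletal atoms keep the target numbering in all intermediates (C1 = CH(OAc), C3 = C(CH3)(OAc), C5 = ring-fusion CH, C7 = ketone carbon, C8=C9 alkene, N12, C16 = quaternary carbon).
Remark: C16 (steps 7 to 16) and C1 (steps 9 to 15) are carried as epimer mixtures and are left undefined in the SMILES; C1 is reset in step 16 and C16 in step 17.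
Remark: tert-butyl N-allylcarbamate, 5-bromopent-2-ene and [2-(chloromethyl)allyl]trimethylsilane are taken as purchasable; the target is treated as the amino ketone drawn, any transannular N12–C7 carbinolamine being the same compound in equilibrium.

**Route**

Step 1
Reactants: 1 (R)-(+)-pulegone
Product: 2 pulegone oxide, (6R)-2,2,6-trimethyl-1-oxaspiro[2.5]octan-4-one (both epoxide epimers)
Conditions: 30% H2O2, LiOH (cat.), MeOH, 0 °C → rt
Reagents that add atoms: hydrogen peroxide, OO
Why: Weitz–Scheffer nucleophilic epoxidation of the tetrasubstituted enone, which leaves the methyl-bearing centre untouched and creates a spiro centre that is lost again in step 2.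

Step 2
Reactants: 2 pulegone oxide
Product: 3 (5R)-5-methyl-2-(phenylsulfanyl)cyclohexan-1-one (C2 epimers)
Conditions: PhSNa (1.2 equiv), THF, reflux; H2O work-up
Reagents that add atoms: sodium thiophenolate, [Na+].[S-]c1ccccc1
Why: The thiolate opens the epoxy ketone at the α-carbon and the tertiary alkoxide so formed fragments by retro-aldol loss of acetone, a known degradation of pulegone oxide.

Step 3
Reactants: 3 (5R)-5-methyl-2-(phenylsulfanyl)cyclohexan-1-one
Product: 5 (R)-5-methylcyclohex-2-en-1-one, via sulfoxide 4 (not isolated)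
Conditions: mCPBA (1.0 equiv), CH2Cl2, −78 °C; then CaCO3, toluene, 110 °C
Reagents that add atoms: none
Why: Sulfide oxidation followed by thermal syn-elimination of the α-sulfinyl ketone should give the enone regiospecifically, since only the ring CH2 next to the sulfur-bearing carbon offers β-hydrogens.

Step 4
Reactants: 5 (R)-5-methylcyclohex-2-en-1-one
Product: 6 (R)-2-iodo-5-methylcyclohex-2-en-1-one
Conditions: I2, pyridine/CH2Cl2 (1:1), 0 °C → rt
Reagents that add atoms: iodine, II
Why: Pyridine-mediated α-iodination of a cyclic enone by conjugate addition, iodination of the enolate and elimination.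

Step 5
Reactants: 7 tert-butyl N-allylcarbamate; 8 5-bromopent-2-ene (E/Z mixture)
Product: 9 tert-butyl N-allyl-N-(pent-3-en-1-yl)carbamate
Conditions: NaH, Bu4NI (cat.), DMF, 0 °C → rt
Reagents that add atoms: none
Why: SN2 N-alkylation of the carbamate anion by the primary bromide; the pentenyl group is a masked C9 aldehyde carrying N12, C11 and C10.

Step 6
Reactants: 9 tert-butyl N-allyl-N-(pent-3-en-1-yl)carbamate; 6 (R)-2-iodo-5-methylcyclohex-2-en-1-one
Product: 11 enone tert-butyl N-{3-[(4R)-4-methyl-6-oxocyclohex-1-en-1-yl]propyl}-N-(pent-3-en-1-yl)carbamate, via alkylborane 10 (not isolated)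
Conditions: 9-BBN-H (1.05 equiv), THF, 0 °C → rt; then 6, PdCl2(dppf) (5 mol%), Ph3As (5 mol%), Cs2CO3, DMF/H2O, rt
Reagents that add atoms: none
Why: 9-BBN hydroborates the monosubstituted N-allyl alkene far faster than the 1,2-disubstituted one, and B-alkyl Suzuki–Miyaura coupling with the 2-iodoenone then forms C15–C16.

Step 7
Reactants: 11 enone; 12 [2-(chloromethyl)prop-2-en-1-yl]trimethylsilane
Product: 13 keto allylic chloride [ring A with C1 ketone; (3R)-methyl; (5S)-CH2C(=CH2)CH2Cl trans to the methyl; (CH2)3N(Boc)(CH2)2CH=CHCH3 on C16; both C16 epimers]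
Conditions: TiCl4 (2 equiv), CH2Cl2, −78 °C; H2O quench
Reagents that add atoms: none
Why: Hosomi–Sakurai conjugate addition forms C5–C6 by axial attack anti to the C3 methyl group, the established trans selectivity of 5-methylcyclohexenones, while C16 is protonated without control, which does not matter.

Step 8
Reactants: 13 keto allylic chloride
Product: 14 keto allylphosphonate [as 13 with CH2C(=CH2)CH2P(O)(OMe)2 on C5]
Conditions: P(OMe)3 (neat), NaI (10 mol%), 100 °C
Reagents that add atoms: trimethyl phosphite, COP(OC)OC
Why: Michaelis–Arbuzov reaction of the allylic chloride, with iodide catalysis keeping the temperature below that at which the Boc group is lost.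

Step 9
Reactants: 14 keto allylphosphonate
Product: 15 hydroxy allylphosphonate [as 14 with C1–OH; C1 and C16 epimers]
Conditions: NaBH4, MeOH, 0 °C
Reagents that add atoms: none
Why: Borohydride reduction of the only ketone masks C1 for the later ketalisation of C7; the C1 centre is temporary and is removed in step 16.

Step 10
Reactants: 15 hydroxy allylphosphonate
Product: 16 acetoxy allylphosphonate [as 15 with C1–OAc]
Conditions: Ac2O, pyridine, DMAP (cat.), CH2Cl2, rt
Reagents that add atoms: acetic anhydride, CC(=O)OC(C)=O
Why: DMAP-catalysed acetylation gives an ester that is inert to ozone, bromine and silyl triflate and that can be removed without fluoride or acid.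

Step 11
Reactants: 16 acetoxy allylphosphonate
Product: 17 aldehyde β-ketophosphonate [C5–CH2C(=O)CH2P(O)(OMe)2; C16–(CH2)3N(Boc)CH2CH2CHO; C1–OAc]
Conditions: O3, CH2Cl2/MeOH (4:1), −78 °C; then Me2S, −78 °C → rt
Reagents that add atoms: ozone, [O-][O+]=O
Why: Ozonolysis with reductive work-up cleaves both alkenes at once, the 1,1-disubstituted one to the C7 ketone of a β-ketophosphonate and the 1,2-disubstituted one to the C9 aldehyde.

Step 12
Reactants: 17 aldehyde β-ketophosphonate
Product: 18 macrocyclic (E)-enone [twelve-membered ring C5 to C16 through N12(Boc) fused to ring A; C7 ketone; (8E)-C8=C9; C1–OAc]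
Conditions: LiCl, i-Pr2NEt, MeCN (1 mM, slow addition of 17), rt → 40 °C
Reagents that add atoms: none
Why: Horner–Wadsworth–Emmons macrocyclisation under Masamune–Roush conditions, in which the amine base deprotonates only the β-ketophosphonate and the olefination is E-selective, closes the twelve-membered ring at C8=C9.

Step 13
Reactants: 18 macrocyclic (E)-enone
Product: 20 macrocyclic (Z)-α-bromoenone [as 18 with Br on C8 cis to C10], via dibromide 19 (not isolated)
Conditions: Br2 (1.05 equiv), CH2Cl2, −78 → 0 °C; then Et3N, 0 °C → rt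
Reagents that add atoms: bromine, BrBr
Why: Bromine addition and amine-induced E1cB loss of hydrogen bromide through the C7 enolate should give the conjugated isomer with the acyl group trans to C10 (bromine cis to C10), a ring-trans alkene that a twelve-membered ring holds without strain.

Step 14
Reactants: 20 macrocyclic (Z)-α-bromoenone
Product: 21 bromoalkene ketal acetate [as 20 with C7 as 1,3-dioxolane]
Conditions: Me3SiOCH2CH2OSiMe3, Me3SiOTf (10 mol%), CH2Cl2, −78 → −20 °C; pyridine quench
Reagents that add atoms: 1,2-bis(trimethylsilyloxy)ethane, C[Si](C)(C)OCCO[Si](C)(C)C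
Why: Silyl-triflate-catalysed ketalisation (Noyori conditions) protects an enone carbonyl at low temperature without moving or isomerising the double bond, and C7 is the only ketone present because C1 is an ester.

Step 15
Reactants: 21 bromoalkene ketal acetate
Product: 22 bromoalkene ketal alcohol [as 21 with C1–OH]
Conditions: K2CO3, MeOH, rt
Reagents that add atoms: none
Why: Base-catalysed methanolysis of the acetate, to which the vinyl bromide, the dioxolane and the carbamate are inert.

Step 16
Reactants: 22 bromoalkene ketal alcohol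
Product: 23 macrocyclic bromoalkene ketone [(3R,5S,8Z); C1 ketone; C7 dioxolane; N-Boc; both C16 epimers]
Conditions: Dess–Martin periodinane, NaHCO3, CH2Cl2, rt
Reagents that add atoms: none
Why: Buffered Dess–Martin oxidation of the secondary alcohol restores the C1 ketone and merges the C1 epimers.

Step 17
Reactants: 23 macrocyclic bromoalkene ketone
Product: 25 tricyclic ketone [(3R,5S,16S,8E); rings A B C; C1 ketone; C7 dioxolane; N-Boc], via potassium enolate 24 (not isolated)
Conditions: KOt-Bu (1.3 equiv), Pd2(dba)3 (5 mol%), P(t-Bu)3 (12 mol%), degassed THF (5 mM), rt → 50 °C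
Reagents that add atoms: none
Why: Proposed new method: KOt-Bu turns either C16 epimer of 23 into the same tetrasubstituted enolate 24, zerovalent palladium bearing P(t-Bu)3 inserts into the C8–Br bond with retention, the enolate replaces bromide on the divalent alkenylpalladium, and reductive elimination joins C8 to C16; the closest known reaction type is the palladium-catalysed intramolecular α-alkenylation of ketone enolates with vinyl bromides, which has not been run across a macrocycle. Ring B closes as the five-membered ring C16–C5–C6–C7–C8 through a six-membered palladacycle, and ring C is not closed by a separate event but is the nine-membered remainder (C8 to C16 through N12) of the twelve-membered ring once the transannular bond exists. The only new stereocentre, quaternary C16, is controlled by the fixed C5 centre, because the three-atom tether C5–C6–C7 can bring C8 only to the enolate face that carries the C5–C6 bond, so the A/B fusion must be cis. The step needs bonding at C16 and not at C2, which ring size secures (C2 would demand a seven-membered ring through an eight-membered palladacycle) together with the preference for the more substituted enolate, and it needs C7 to stay non-enolisable, which the dioxolane secures. Bromine stands cis to C10 in 23 and both organometallic steps retain geometry, so C16 ends up cis to C10, the only alkene geometry a nine-membered ring can hold. Near-stoichiometric base and high dilution are chosen so that anti-elimination of hydrogen bromide (H9 is trans to bromine) and intermolecular coupling do not compete.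

Step 18
Reactants: 25 tricyclic ketone
Product: 27 tricyclic enone [C1 ketone conjugated with C2=C3(CH3)], via trimethylsilyl enol ether 26 (not isolated)
Conditions: LiN(i-Pr)2, THF, −78 °C; Me3SiCl; then Pd(OAc)2 (1.1 equiv), MeCN, rt
Reagents that add atoms: none
Why: Saegusa–Ito oxidation, in which C2 is the only enolisable position because C16 is quaternary and β-hydride loss from C3 gives the enone; the C3 centre is given up here and rebuilt in steps 20 and 21.

Step 19
Reactants: 27 tricyclic enone
Product: 28 allylic alcohol [(1S)-C1–OH cis to the C16–C8 bond]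
Conditions: NaBH4, CeCl3·7H2O, MeOH, −78 → −40 °C
Reagents that add atoms: none
Why: Luche 1,2-reduction, in which axial hydride delivery from the face opposite the pseudo-axial C16–C8 bond and ring C should place the C1 hydroxyl cis to C8.

Step 20
Reactants: 28 allylic alcohol
Product: 29 epoxy alcohol [C2–C3 epoxide cis to the C1 hydroxyl]
Conditions: VO(acac)2 (5 mol%), t-BuOOH (1.2 equiv), CH2Cl2, 0 °C
Reagents that add atoms: tert-butyl hydroperoxide, CC(C)(C)OO
Why: Hydroxyl-directed vanadium-catalysed epoxidation delivers oxygen to C2=C3 on the face of the allylic C1 hydroxyl, setting C2 and C3, and should be much faster at this allylic alkene than at the homoallylic C8=C9.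

Step 21
Reactants: 29 epoxy alcohol
Product: 30 cis-1,3-diol [(1S,3S); secondary C1–OH and tertiary C3–OH on the same face; C3 methyl on the other]
Conditions: LiBHEt3, THF, 0 °C → rt; H2O work-up
Reagents that add atoms: none
Why: Hydride opens the epoxide by SN2 attack at the secondary C2 and not at the tertiary C3, so the C3–O bond made in step 20 is kept.

Step 22
Reactants: 30 cis-1,3-diol
Product: 31 diacetate ketal [C1–OAc and C3–OAc; C7 dioxolane; N-Boc]
Conditions: Ac2O, DMAP, Et3N, CH2Cl2, 40 °C
Reagents that add atoms: acetic anhydride, CC(=O)OC(C)=O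
Why: DMAP-mediated (Steglich-type) acylation esterifies the secondary alcohol quickly and the tertiary one on warming.

Step 23
Reactants: 31 diacetate ketal
Product: 32 N-Boc diacetate enone [C7 ketone conjugated with C8=C9]
Conditions: PPTS (20 mol%), acetone/H2O (5:1), 50 °C
Reagents that add atoms: water, O
Why: Mild acid hydrolysis of the allylic dioxolane, with an acid too weak to ionise the tertiary acetate or remove the Boc group.

Step 24
Reactants: 32 N-Boc diacetate enone
Product: 34 CNP0120442.1 (target), via trimethylsilyl carbamate 33 (not isolated)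
Conditions: Me3SiOTf, 2,6-lutidine, CH2Cl2, 0 °C; then MeOH, rt; aq. NaHCO3
Reagents that add atoms: none
Why: Silyl triflate with 2,6-lutidine converts the Boc group into a silyl carbamate under buffered conditions known to spare tert-alkyl esters, and methanolysis with loss of carbon dioxide frees the secondary amine.

**Compound list**

1 | (R)-(+)-pulegone | O=C1C[C@H](C)CCC1=C(C)C | starting material
2 | pulegone oxide, (6R)-2,2,6-trimethyl-1-oxaspiro[2.5]octan-4-one (both epoxide epimers) | O=C1C[C@H](C)CCC12OC2(C)C | intermediate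
3 | (5R)-5-methyl-2-(phenylsulfanyl)cyclohexan-1-one (C2 epimers) | O=C1C[C@H](C)CCC1Sc1ccccc1 | intermediate
4 | sulfoxide, (5R)-5-methyl-2-(phenylsulfinyl)cyclohexan-1-one (not isolated) | O=C1C[C@H](C)CCC1S(=O)c1ccccc1 | intermediate
5 | (R)-5-methylcyclohex-2-en-1-one | O=C1C[C@H](C)CC=C1 | intermediate
6 | (R)-2-iodo-5-methylcyclohex-2-en-1-one | O=C1C[C@H](C)CC=C1I | intermediate
7 | tert-butyl N-allylcarbamate | C=CCNC(=O)OC(C)(C)C | starting material
8 | 5-bromopent-2-ene (E/Z mixture) | CC=CCCBr | starting material
9 | tert-butyl N-allyl-N-(pent-3-en-1-yl)carbamate | C=CCN(CCC=CC)C(=O)OC(C)(C)C | intermediate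
10 | alkylborane, tert-butyl N-[3-(9-borabicyclo[3.3.1]nonan-9-yl)propyl]-N-(pent-3-en-1-yl)carbamate (not isolated) | CC=CCCN(CCCB1C2CCCC1CCC2)C(=O)OC(C)(C)C | intermediate
11 | enone, tert-butyl N-{3-[(4R)-4-methyl-6-oxocyclohex-1-en-1-yl]propyl}-N-(pent-3-en-1-yl)carbamate | O=C1C[C@H](C)CC=C1CCCN(CCC=CC)C(=O)OC(C)(C)C | intermediate
12 | [2-(chloromethyl)prop-2-en-1-yl]trimethylsilane | C=C(CCl)C[Si](C)(C)C | starting material
13 | keto allylic chloride: ring A with C1 ketone, (3R)-methyl, (5S)-CH2C(=CH2)CH2Cl trans to the methyl, (CH2)3N(Boc)(CH2)2CH=CHCH3 on C16 (C16 epimers) | O=C1C[C@H](C)C[C@@H](CC(=C)CCl)C1CCCN(CCC=CC)C(=O)OC(C)(C)C | intermediate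
14 | keto allylphosphonate: as 13 with CH2C(=CH2)CH2P(O)(OMe)2 on C5 | O=C1C[C@H](C)C[C@@H](CC(=C)CP(=O)(OC)OC)C1CCCN(CCC=CC)C(=O)OC(C)(C)C | intermediate
15 | hydroxy allylphosphonate: as 14 with C1–OH (C1 and C16 epimers) | OC1C[C@H](C)C[C@@H](CC(=C)CP(=O)(OC)OC)C1CCCN(CCC=CC)C(=O)OC(C)(C)C | intermediate
16 | acetoxy allylphosphonate: as 15 with C1–OAc | CC(=O)OC1C[C@H](C)C[C@@H](CC(=C)CP(=O)(OC)OC)C1CCCN(CCC=CC)C(=O)OC(C)(C)C | intermediate
17 | aldehyde β-ketophosphonate: C5–CH2C(=O)CH2P(O)(OMe)2, C16–(CH2)3N(Boc)CH2CH2CHO, C1–OAc | CC(=O)OC1C[C@H](C)C[C@@H](CC(=O)CP(=O)(OC)OC)C1CCCN(CCC=O)C(=O)OC(C)(C)C | intermediate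
18 | macrocyclic (E)-enone: twelve-membered ring (C5 to C16 through N-Boc) fused to ring A, C7 ketone, (8E)-alkene, C1–OAc | CC(=O)OC1C[C@H](C)C[C@H]2CC(=O)/C=C/CCN(C(=O)OC(C)(C)C)CCCC12 | intermediate
19 | dibromide: as 18 with Br on C8 and C9 (not isolated) | CC(=O)OC1C[C@H](C)C[C@H]2CC(=O)C(Br)C(Br)CCN(C(=O)OC(C)(C)C)CCCC12 | intermediate
20 | macrocyclic (Z)-α-bromoenone: as 18 with Br on C8 cis to C10 | CC(=O)OC1C[C@H](C)C[C@H]2CC(=O)/C(Br)=C/CCN(C(=O)OC(C)(C)C)CCCC12 | intermediate
21 | bromoalkene ketal acetate: as 20 with C7 as 1,3-dioxolane | CC(=O)OC1C[C@H](C)C[C@H]2CC3(OCCO3)/C(Br)=C/CCN(C(=O)OC(C)(C)C)CCCC12 | intermediate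
22 | bromoalkene ketal alcohol: as 21 with C1–OH | OC1C[C@H](C)C[C@H]2CC3(OCCO3)/C(Br)=C/CCN(C(=O)OC(C)(C)C)CCCC12 | intermediate
23 | macrocyclic bromoalkene ketone (3R,5S,8Z): C1 ketone, C7 dioxolane, N-Boc (C16 epimers) | O=C1C[C@H](C)C[C@H]2CC3(OCCO3)/C(Br)=C/CCN(C(=O)OC(C)(C)C)CCCC12 | intermediate
24 | potassium enolate of 23 (C1=C16; not isolated) | [K+].[O-]C1=C2CCCN(C(=O)OC(C)(C)C)CC/C=C(Br)/C3(OCCO3)C[C@@H]2C[C@@H](C)C1 | intermediate
25 | tricyclic ketone (3R,5S,16S,8E): rings A, B, C; C1 ketone; C7 dioxolane; N-Boc | O=C1C[C@H](C)C[C@H]2CC3(OCCO3)/C4=C/CCN(C(=O)OC(C)(C)C)CCC[C@@]421 | intermediate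
26 | trimethylsilyl enol ether of 25 (C1=C2; not isolated) | C[Si](C)(C)OC1=C[C@H](C)C[C@H]2CC3(OCCO3)/C4=C/CCN(C(=O)OC(C)(C)C)CCC[C@@]421 | intermediate
27 | tricyclic enone (5S,16S,8E): C1 ketone conjugated with C2=C3(CH3) | O=C1C=C(C)C[C@H]2CC3(OCCO3)/C4=C/CCN(C(=O)OC(C)(C)C)CCC[C@@]421 | intermediate
28 | allylic alcohol (1S,5S,16S): C1–OH cis to the C16–C8 bond | O[C@H]1C=C(C)C[C@H]2CC3(OCCO3)/C4=C/CCN(C(=O)OC(C)(C)C)CCC[C@@]421 | intermediate
29 | epoxy alcohol: C2–C3 epoxide cis to the C1 hydroxyl | O[C@H]1[C@H]2O[C@@]2(C)C[C@H]3CC4(OCCO4)/C5=C/CCN(C(=O)OC(C)(C)C)CCC[C@@]531 | intermediate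
30 | cis-1,3-diol (1S,3S,5S,16S): C1–OH and tertiary C3–OH cis | O[C@H]1C[C@@](C)(O)C[C@H]2CC3(OCCO3)/C4=C/CCN(C(=O)OC(C)(C)C)CCC[C@@]421 | intermediate
31 | diacetate ketal: C1–OAc, C3–OAc, C7 dioxolane, N-Boc | CC(=O)O[C@H]1C[C@@](C)(OC(C)=O)C[C@H]2CC3(OCCO3)/C4=C/CCN(C(=O)OC(C)(C)C)CCC[C@@]421 | intermediate
32 | N-Boc diacetate enone: C7 ketone conjugated with (8E)-C8=C9 | CC(=O)O[C@H]1C[C@@](C)(OC(C)=O)C[C@H]2CC(=O)/C3=C/CCN(C(=O)OC(C)(C)C)CCC[C@@]321 | intermediate
33 | trimethylsilyl carbamate of the target amine (not isolated) | CC(=O)O[C@H]1C[C@@](C)(OC(C)=O)C[C@H]2CC(=O)/C3=C/CCN(C(=O)O[Si](C)(C)C)CCC[C@@]321 | intermediate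
34 | CNP0120442.1, (1S,3S,5S,16S,8E) in skeletal numbering | CC(=O)O[C@H]1C[C@@](C)(OC(C)=O)C[C@H]2CC(=O)/C3=C/CCNCCC[C@@]321 | target

**Step count**

Total step count: 24.
Longest linear sequence: 23 steps (1 → 34 through steps 1–4 and 6–24; step 5 makes carbamate 9).

**Steps most likely to fail**

Step 17 (transannular coupling). The base may remove hydrogen bromide across C8–C9 by anti-elimination to give the cycloalkyne. The ring may also stay in conformations in which the alkenylpalladium never meets the enolate carbon, so that protodebromination and oligomerisation take over. The fallback is base-free, uses known reaction types, sets out from 23 and returns at 25. Silylation of 23 under equilibrating conditions (t-BuMe2SiOTf, Et3N, CH2Cl2, rt) should give the more substituted tert-butyldimethylsilyl enol ether F1 (C1=C16). Bu3SnH and AIBN (benzene, 80 °C, syringe pump, 5 mM) then generate the C8 alkenyl radical, which closes ring B by 5-exo attack on C16 of the enol ether. This is a tin-hydride alkenyl-radical cyclisation of the kind long used to build quaternary ring-fusion carbons. The α-silyloxy radical at C1 takes hydrogen from the stannane and gives the tricyclic silyl ether F2 (C1 epimers). Bu4NF in THF frees the tricyclic alcohol F3, and Dess–Martin periodinane oxidises it to 25. The alkenyl radical inverts freely, so the alkene geometry is dictated by the nine-membered ring, and the cis A/B fusion is again forced by the C5–C6–C7 tether.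

Step 19 (Luche reduction). Facial selectivity of hydride delivery to C1 may be poor or reversed, which would also misplace the directed epoxide and with it the C3 oxygen. The fallback sets out from 27 and returns at 28. If the reduction gives mainly the C1-epimeric allylic alcohol F4, that alcohol is inverted by a Mitsunobu reaction (4-nitrobenzoic acid, PPh3, DIAD, toluene, 0 °C → rt). This gives the 4-nitrobenzoate F5 with the required C1 configuration, and K2CO3 in MeOH releases 28.

Step 13 (bromination and dehydrobromination). Geometric control may be lost when hydrogen bromide is eliminated inside the twelve-membered ring, and bromination may also occur at C6. The isomer with bromine trans to C10 cannot give a nine-membered ring in step 17. The fallback sets out from 17 and returns at 20; it puts bromine in place before the alkene is made, so that the olefination sets the geometry. The phosphonate-bearing carbon of 17 is brominated (N-bromosuccinimide, Mg(ClO4)2 (10 mol%), MeCN, 0 °C) to give the α-bromo-β-ketophosphonate aldehyde F6. Horner–Wadsworth–Emmons macrocyclisation of F6 (LiCl, i-Pr2NEt, MeCN, 1 mM) should give 20 directly. The acyl group and C10 end up trans, as in any stabilised phosphonate olefination, which places bromine cis to C10.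

**Further compounds**

F1 | step 17 | tert-butyldimethylsilyl enol ether of 23 (C1=C16) | CC(C)(C)[Si](C)(C)OC1=C2CCCN(C(=O)OC(C)(C)C)CC/C=C(Br)/C3(OCCO3)C[C@@H]2C[C@@H](C)C1
F2 | step 17 | tricyclic C1 tert-butyldimethylsilyl ether (C1 epimers) | CC(C)(C)[Si](C)(C)OC1C[C@H](C)C[C@H]2CC3(OCCO3)/C4=C/CCN(C(=O)OC(C)(C)C)CCC[C@@]421
F3 | step 17 | tricyclic C1 alcohol (C1 epimers) | OC1C[C@H](C)C[C@H]2CC3(OCCO3)/C4=C/CCN(C(=O)OC(C)(C)C)CCC[C@@]421
F4 | step 19 | C1 epimer of allylic alcohol 28 | O[C@@H]1C=C(C)C[C@H]2CC3(OCCO3)/C4=C/CCN(C(=O)OC(C)(C)C)CCC[C@@]421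
F5 | step 19 | 4-nitrobenzoate of allylic alcohol 28 | O=C(O[C@H]1C=C(C)C[C@H]2CC3(OCCO3)/C4=C/CCN(C(=O)OC(C)(C)C)CCC[C@@]421)c1ccc(cc1)[N+](=O)[O-]
F6 | step 13 | α-bromo-β-ketophosphonate aldehyde (17 with Br on the phosphonate carbon) | CC(=O)OC1C[C@H](C)C[C@@H](CC(=O)C(Br)P(=O)(OC)OC)C1CCCN(CCC=O)C(=O)OC(C)(C)C
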